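**Retrosynthetic overview**
- The target is cut at the ester C–O bond into 19-(furan-2-yl)nonadeca-5,7-diynoic acid and 21-(furan-2-yl)henicosa-14,16-diyn-1-ol, joined last by carbodiimide esterification.
- Feature used: in the acyl chain the carboxyl carbon C1 and the first diyne carbon C5 are linked by three methylenes (C2, C3, C4), and C6 already carries the C7≡C8 alkyne. C1 to C6 are therefore the six carbons of a cyclohexanone ring cut open between C1 and C6.
- The acid comes from the 5,7-diynal, released from a 2-alkynyl-2,3-epoxycyclohexanone by Eschenmoser–Tanabe fragmentation, which makes C5≡C6 and the C1 aldehyde together without any alkyne–alkyne coupling. The epoxy ketone comes from 2-iodocyclohex-2-en-1-one and 2-(tridec-12-yn-1-yl)furan (Sonogashira coupling, then nucleophilic epoxidation).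
- The alcohol comes from a Cadiot–Chodkiewicz coupling of 15-bromopentadec-14-yn-1-ol (prop-2-yn-1-ol plus 1-bromododecane, alkyne zipper, bromination) with 2-(hex-5-yn-1-yl)furan. Both furylalkyl chains are drawn from one batch of 2-lithiofuran, alkylated with 1,11-dibromoundecane and with 1,4-dibromobutane.
- Ring order: both furans and the cyclohexenone ring are bought. The only ring made is the oxirane (step 6), and it is consumed together with the carbocycle in step 7, so the target keeps only the two furans.

Key step: step 7

Remark: the target has no stereocentre, and the epoxy ketone and its two hydrazone-stage descendants are handled as racemates whose stereocentres vanish in the key step; a 2-alkylfuran is assumed not to tolerate electrophilic halogen sources (chlorite/hypochlorite, NBS), which fixes the oxidant of step 8 and the choice of bromoalkyne partner in step 14.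

**Route**

Step 1
Reactants: 1 furan
Product: 2 2-lithiofuran (prepared and kept as a THF solution)
Conditions: furan (1.1 equiv), n-BuLi (1.0 equiv), THF, 0 °C, 1 h; solution held at 0 °C and divided into two portions for steps 2 and 9
Reagents that add atoms: n-butyllithium, [Li]CCCC
Why: Deprotonation (α-lithiation) of furan at C2 next to the ring oxygen by n-BuLi, run with a slight excess of furan so that no butyllithium is left to attack the dibromides, should give a solution that is stable in THF at 0 °C long enough for one batch to serve both alkylations.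

Step 2
Reactants: 2 2-lithiofuran (first portion of the solution); 3 1,11-dibromoundecane
Product: 4 2-(11-bromoundecyl)furan
Conditions: 3 (3 equiv), THF, −78 °C, solution of 2 added slowly; then −78 → 20 °C
Reagents that add atoms: none
Why: The furyllithium displaces one primary bromide (SN2 alkylation), and inverse addition into an excess of the dibromide suppresses double alkylation.

Step 3
Reactants: 4 2-(11-bromoundecyl)furan
Product: 5 2-(tridec-12-yn-1-yl)furan
Conditions: LiC≡CH·H2N(CH2)2NH2, DMSO, 20 °C
Reagents that add atoms: lithium acetylide ethylenediamine complex, [Li]C#C.NCCN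
Why: SN2 alkylation of lithium acetylide by the primary bromide in a dipolar aprotic solvent should give the terminal alkyne, the furan being inert to the acetylide.

Step 4
Reactants: 6 cyclohex-2-en-1-one
Product: 7 2-iodocyclohex-2-en-1-one
Conditions: I2, pyridine, CH2Cl2, 0 → 20 °C
Reagents that add atoms: iodine, II
Why: α-Iodination of the enone by a Baylis–Hillman-type addition–elimination sequence, in which pyridine adds to C3, the resulting enolate is iodinated at C2 and pyridine is lost again.

Step 5
Reactants: 5 2-(tridec-12-yn-1-yl)furan; 7 2-iodocyclohex-2-en-1-one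
Product: 8 2-[13-(furan-2-yl)tridec-1-yn-1-yl]cyclohex-2-en-1-one
Conditions: PdCl2(PPh3)2 (cat.), CuI (cat.), i-Pr2NH, THF, 0 °C
Reagents that add atoms: none
Why: Sonogashira coupling, in which the electron-poor vinyl iodide adds quickly to zerovalent palladium and couples with terminal alkyne 5 under CuI co-catalysis at a temperature the base-sensitive iodoenone tolerates.

Step 6
Reactants: 8 2-[13-(furan-2-yl)tridec-1-yn-1-yl]cyclohex-2-en-1-one
Product: 9 rac-(1R,6R)-1-[13-(furan-2-yl)tridec-1-yn-1-yl]-7-oxabicyclo[4.1.0]heptan-2-one
Conditions: 30% aq. H2O2, NaOH (cat.), MeOH, 0 °C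
Reagents that add atoms: hydrogen peroxide, OO
Why: Weitz–Scheffer nucleophilic epoxidation, in which hydroperoxide adds to C3 of the enone and the enolate closes onto oxygen; the oxirane is cis-fused by ring constraint and racemic because nothing chiral is present, and the basic peroxide leaves furan and alkyne alone.

Step 7
Reactants: 9 rac-(1R,6R)-1-[13-(furan-2-yl)tridec-1-yn-1-yl]-7-oxabicyclo[4.1.0]heptan-2-one
Product: 12 19-(furan-2-yl)nonadeca-5,7-diynal, via sulfonylhydrazone 10 (not isolated), via azoalkene alcohol 11 (not isolated)
Conditions: 2,4-(O2N)2C6H3SO2NHNH2 (1.05 equiv), THF, −15 → 0 °C; then pyridine (2 equiv), 0 → 20 °C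
Reagents that add atoms: none
Why: Proposed new method: the ketone of 9 condenses with the sulfonylhydrazide to hydrazone 10, pyridine removes its acidic N–H and the oxirane C–O bond at the alkynyl-bearing carbon opens to give azoalkene 11, whose alkoxide then collapses in a Grob-type fragmentation that cleaves the bond between the carbinol carbon and the alkynyl-bearing carbon, expels N2 and 2,4-dinitrobenzenesulfinate and delivers the C5≡C6 triple bond and the C1 aldehyde in one event. The closest known reaction type is the Eschenmoser–Tanabe fragmentation of cyclic α,β-epoxy ketone sulfonylhydrazones to acetylenic ketones and aldehydes; what is new is the alkynyl group on the epoxide carbon, so that the triple bond is formed in conjugation with an existing one, and this group should only stabilise the azo-enyne stage and the developing diyne. No ring is closed (the oxirane and the six-membered carbocycle are both opened) and no stereocentre is formed, the two of 9 being destroyed. The regiochemistry needed is fixed by the substrate, since only the former carbonyl carbon and its epoxide neighbour can become the alkyne and only the oxirane CH can become the carbonyl. Chemoselectivity rests on using close to one equivalent of hydrazide, so that aldehyde 12 is not consumed as a second hydrazone, and on a medium free of strong acid, which the 2-alkylfuran requires. The dinitro reagent is preferred to TsNHNH2 because aldehyde-forming cases fragment poorly with the latter, whereas its more acidic hydrazone and better sulfinate leaving group should allow fragmentation at or below 20 °C.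

Step 8
Reactants: 12 19-(furan-2-yl)nonadeca-5,7-diynal
Product: 13 19-(furan-2-yl)nonadeca-5,7-diynoic acid
Conditions: Ag2O, NaOH, THF/EtOH/H2O, 0 → 20 °C; then 1 M HCl to pH 3–4, 0 °C
Reagents that add atoms: sodium hydroxide in water (its oxygen becomes the second carboxyl oxygen), [Na+].[OH-]
Why: Tollens-type oxidation of the aldehyde hydrate by Ag2O uses no electrophilic halogen or peracid, so the internal diyne and the 2-alkylfuran (which a chlorite oxidation would risk opening to a 4-oxo-enoic acid) should survive.

Step 9
Reactants: 2 2-lithiofuran (second portion of the solution); 14 1,4-dibromobutane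
Product: 15 2-(4-bromobutyl)furan
Conditions: 14 (3 equiv), THF, −78 °C, solution of 2 added slowly; then −78 → 20 °C
Reagents that add atoms: none
Why: Same SN2 mono-alkylation of the furyllithium as in step 2, with inverse addition into excess dibromide to avoid the bis-furyl product.

Step 10
Reactants: 15 2-(4-bromobutyl)furan
Product: 16 2-(hex-5-yn-1-yl)furan
Conditions: LiC≡CH·H2N(CH2)2NH2, DMSO, 20 °C
Reagents that add atoms: lithium acetylide ethylenediamine complex, [Li]C#C.NCCN
Why: SN2 alkylation of lithium acetylide by the primary bromide, as in step 3.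

Step 11
Reactants: 17 prop-2-yn-1-ol; 18 1-bromododecane
Product: 20 pentadec-2-yn-1-ol, via dilithiated prop-2-yn-1-ol 19 (not isolated)
Conditions: n-BuLi (2.1 equiv), THF/DMPU, −78 → 0 °C; then 18, 0 → 20 °C; then H2O
Reagents that add atoms: none
Why: Double deprotonation gives the C,O-dilithio species, which is alkylated by the primary bromide at the far more nucleophilic acetylide carbon (acetylide SN2 alkylation).

Step 12
Reactants: 20 pentadec-2-yn-1-ol
Product: 21 pentadec-14-yn-1-ol
Conditions: KH, H2N(CH2)3NH2, 20 °C; then 20, 0 → 20 °C; then H2O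
Reagents that add atoms: none
Why: Alkyne zipper isomerisation, in which KNH(CH2)3NH2 moves the triple bond along the chain by propargyl–allenyl proton shifts until the terminal acetylide forms irreversibly, the alkoxide end blocking migration the other way.

Step 13
Reactants: 21 pentadec-14-yn-1-ol
Product: 22 15-bromopentadec-14-yn-1-ol
Conditions: NBS, AgNO3 (cat.), acetone, 20 °C, dark
Reagents that add atoms: N-bromosuccinimide, O=C1CCC(=O)N1Br
Why: Silver-catalysed electrophilic bromination of the terminal alkyne C–H; the bromoalkyne is put on this furan-free partner because NBS would brominate a 2-alkylfuran ring.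

Step 14
Reactants: 22 15-bromopentadec-14-yn-1-ol; 16 2-(hex-5-yn-1-yl)furan
Product: 23 21-(furan-2-yl)henicosa-14,16-diyn-1-ol
Conditions: CuCl (cat.), NH2OH·HCl, 30% aq. n-BuNH2, THF/MeOH, 0 °C
Reagents that add atoms: none
Why: Cadiot–Chodkiewicz coupling of terminal alkyne 16 with 1-bromoalkyne 22 should give the unsymmetrical 1,3-diyne, NH2OH·HCl keeping copper monovalent so that oxidative homocoupling is suppressed.

Step 15
Reactants: 13 19-(furan-2-yl)nonadeca-5,7-diynoic acid; 23 21-(furan-2-yl)henicosa-14,16-diyn-1-ol
Product: 24 21-(furan-2-yl)henicosa-14,16-diyn-1-yl 19-(furan-2-yl)nonadeca-5,7-diynoate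
Conditions: DCC, DMAP (cat.), CH2Cl2, 0 → 20 °C
Reagents that add atoms: none
Why: Steglich esterification, with carbodiimide activation of the acid and DMAP acyl transfer to the primary alcohol under neutral conditions that both furans and both diynes tolerate.

**Compound list**
1 | furan | c1ccoc1 | starting material
2 | 2-lithiofuran (furan-2-yllithium; prepared and used as a THF solution) | [Li]c1ccco1 | intermediate
3 | 1,11-dibromoundecane | BrCCCCCCCCCCCBr | starting material
4 | 2-(11-bromoundecyl)furan | BrCCCCCCCCCCCc1ccco1 | intermediate
5 | 2-(tridec-12-yn-1-yl)furan | C#CCCCCCCCCCCCc1ccco1 | intermediate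
6 | cyclohex-2-en-1-one | O=C1CCCC=C1 | starting material
7 | 2-iodocyclohex-2-en-1-one | O=C1CCCC=C1I | intermediate
8 | 2-[13-(furan-2-yl)tridec-1-yn-1-yl]cyclohex-2-en-1-one | O=C1CCCC=C1C#CCCCCCCCCCCCc1ccco1 | intermediate
9 | rac-(1R,6R)-1-[13-(furan-2-yl)tridec-1-yn-1-yl]-7-oxabicyclo[4.1.0]heptan-2-one (cis-fused oxirane; racemate, one enantiomer drawn) | O=C1CCC[C@@H]2O[C@]12C#CCCCCCCCCCCCc1ccco1 | intermediate
10 | N'-{1-[13-(furan-2-yl)tridec-1-yn-1-yl]-7-oxabicyclo[4.1.0]heptan-2-ylidene}-2,4-dinitrobenzenesulfonohydrazide (racemate, cis-fused oxirane, one enantiomer drawn, C=N geometry open) | O=S(=O)(NN=C1CCC[C@@H]2O[C@]12C#CCCCCCCCCCCCc1ccco1)c1ccc(cc1[N+](=O)[O-])[N+](=O)[O-] | intermediate (not isolated)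
11 | 3-[(2,4-dinitrophenyl)sulfonyldiazenyl]-2-[13-(furan-2-yl)tridec-1-yn-1-yl]cyclohex-2-en-1-ol (racemate; reacts as its alkoxide) | OC1CCCC(N=NS(=O)(=O)c2ccc(cc2[N+](=O)[O-])[N+](=O)[O-])=C1C#CCCCCCCCCCCCc1ccco1 | intermediate (not isolated)
12 | 19-(furan-2-yl)nonadeca-5,7-diynal | O=CCCCC#CC#CCCCCCCCCCCCc1ccco1 | intermediate
13 | 19-(furan-2-yl)nonadeca-5,7-diynoic acid | OC(=O)CCCC#CC#CCCCCCCCCCCCc1ccco1 | intermediate
14 | 1,4-dibromobutane | BrCCCCBr | starting material
15 | 2-(4-bromobutyl)furan | BrCCCCc1ccco1 | intermediate
16 | 2-(hex-5-yn-1-yl)furan | C#CCCCCc1ccco1 | intermediate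
17 | prop-2-yn-1-ol | OCC#C | starting material
18 | 1-bromododecane | CCCCCCCCCCCCBr | starting material
19 | dilithiated prop-2-yn-1-ol (lithium 3-lithioprop-2-yn-1-olate) | [Li]C#CCO[Li] | intermediate (not isolated)
20 | pentadec-2-yn-1-ol | OCC#CCCCCCCCCCCCC | intermediate
21 | pentadec-14-yn-1-ol | OCCCCCCCCCCCCCC#C | intermediate
22 | 15-bromopentadec-14-yn-1-ol | OCCCCCCCCCCCCCC#CBr | intermediate
23 | 21-(furan-2-yl)henicosa-14,16-diyn-1-ol | OCCCCCCCCCCCCCC#CC#CCCCCc1ccco1 | intermediate
24 | 21-(furan-2-yl)henicosa-14,16-diyn-1-yl 19-(furan-2-yl)nonadeca-5,7-diynoate | O=C(CCCC#CC#CCCCCCCCCCCCc1ccco1)OCCCCCCCCCCCCCC#CC#CCCCCc1ccco1 | target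

**Step count**
Total steps: 15. Longest linear sequence: 8 steps (steps 1, 2, 3, 5, 6, 7, 8, 15).

**Steps most likely to fail**

1. Step 7 (proposed new method). The fragmentation may be diverted: the azo-enyne stage may cyclise or oligomerise instead of fragmenting, or the liberated aldehyde may condense with hydrazide that has not yet reacted. The fallback uses known chemistry and sets out from alkyne 5. Purchased hex-5-ynoic acid (C#CCCCC(=O)O) would be brominated at the alkyne terminus (NBS, AgNO3 cat., acetone) to 6-bromohex-5-ynoic acid F1. This would be joined to 5 by Cadiot–Chodkiewicz coupling (CuCl cat., NH2OH·HCl, aq. n-BuNH2, THF/MeOH, 0 °C, then acidification). The coupling should give acid 13 directly, where the route is rejoined; steps 4 to 8 are then not needed.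

2. Step 8. Aldol self-condensation of the enolisable aldehyde in aqueous hydroxide, or base-induced propargyl-to-allene isomerisation at C4, may compete with the oxidation. The fallback sets out from aldehyde 12. A carbene-catalysed oxidative esterification through the acyl azolium (1,4-dimethyl-1,2,4-triazolium iodide cat., DBU, MnO2, MeOH/CH2Cl2, 20 °C) would give methyl 19-(furan-2-yl)nonadeca-5,7-diynoate F2. Saponification (LiOH, THF/H2O, then pH 4) would return to the route at acid 13.

3. Step 6. Hydroperoxide addition may be slow or reversible at the α-alkynyl-substituted enone, and conjugate addition of methoxide or base-induced degradation of the epoxy ketone may intervene. The fallback sets out from enynone 8. Luche reduction (NaBH4, CeCl3·7H2O, MeOH, 0 °C) would give racemic 2-[13-(furan-2-yl)tridec-1-yn-1-yl]cyclohex-2-en-1-ol F3. Hydroxyl-directed epoxidation (VO(acac)2 cat., t-BuOOH, CH2Cl2, 0 → 20 °C) would give the racemic cis-epoxy alcohol 1-[13-(furan-2-yl)tridec-1-yn-1-yl]-7-oxabicyclo[4.1.0]heptan-2-ol F4. Oxidation with Dess–Martin periodinane (NaHCO3, CH2Cl2, 20 °C) would return to the route at epoxy ketone 9.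

Further compounds
F1 | step 7 | 6-bromohex-5-ynoic acid | OC(=O)CCCC#CBr
F2 | step 8 | methyl 19-(furan-2-yl)nonadeca-5,7-diynoate | COC(=O)CCCC#CC#CCCCCCCCCCCCc1ccco1
F3 | step 6 | racemic 2-[13-(furan-2-yl)tridec-1-yn-1-yl]cyclohex-2-en-1-ol | OC1CCCC=C1C#CCCCCCCCCCCCc1ccco1
F4 | step 6 | racemic 1-[13-(furan-2-yl)tridec-1-yn-1-yl]-7-oxabicyclo[4.1.0]heptan-2-ol with the hydroxyl cis to the epoxide oxygen (one enantiomer drawn) | O[C@@H]1CCC[C@@H]2O[C@]12C#CCCCCCCCCCCCc1ccco1
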